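All runs come from a simulation on assumed constants; the scatter is artificial.

Raising the temperature from 65 °C to 80 °C took the flat level of target down from about 24.5% in larch to about 14.6% in ash, so I doubt your hunch that ash just wants more time. Here is what we have and what is asked.

| setting | ash | larch | flask |
|---|---|---|---|
| solid substrate | 0.76 M | 0.76 M | 0.76 M |
| coupling partner | 1.2 equiv | 1.2 equiv | 1.20 equiv |
| temperature | 80 °C | 65 °C | 80 °C |
| remark | the very flask that is asked about, followed so far | run made earlier |  |
| time |  |  | 4.0 h |

| run | time / min | target / % |
|---|---|---|
| ash | 20.0 | 13.2 |
| ash | 60.0 | 14.6 |
| ash | 120 | 14.6 |
| ash | 180 | 14.1 |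
| ash | 240 | 15.2 |
| larch | 40.0 | 15.5 |
| larch | 120 | 23.8 |
| larch | 240 | 25.1 |
| larch | 360 | 24.1 |
| larch | 480 | 24.5 |

(standard deviation of a reading: 0.3 percentage points)

- amounts and yields of target count solid product too
- given per volume of solution although it is solid: solid substrate, solid product
- the volume of additions can be left aside
- what may be going on: solid substrate <-> dissolved substrate; dissolved substrate + coupling partner -> target; coupling partner -> side product; solid product <-> target; coupling partner -> decomposed reagent
- at the start none of the solid substrate is in solution

- south-west: at 4.0 h add coupling partner, 50.0% of the amount charged, then wait 80 min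
- north: change nothing and wait 80 min more
- north-east: at 4.0 h raise the temperature by 10 K, then wait 80 min

1. target, in percent of the solid substrate first charged, at 4.0 h
2. the remedy with the largest gain of target, or "none" below 2 percentage points (south-west / north / north-east / none)
3. target present, in percent of the solid substrate first charged, after south-west
4. target present, in percent of the solid substrate first charged, after north

I ask first what end state ash must reach. The ash readings stay flat within their scatter from 60.0 min onward, while 85.4% of the solid substrate charged reads as not target, so I take the coupling partner, charged at 1.2 equiv, to be the limiting reagent, lost to its two side routes. The number I carry is the return, 12.2% in ash: the share of the charged coupling partner that ends as target, which is the flat yield divided by the equivalents. In larch it reads 20.4%, so the return is lower in the hotter run.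

Then I ask how fast that end is approached. The reading at 20.0 min stands 1.4 percentage points short of the flat level, which gives, as a reading, a half-life near 5.91 min. The further 80 min is thus 13.5 such half-lives, so I expect nothing from waiting or heating ash. Fresh coupling partner should be used up in that time, and at the same return it adds 7.3 points, which brings ash to 21.9%.

The forecast gives 14.6% now (14.2% to 15%) and 14.6% after north. It chooses south-west and puts that at 23% (20.5% to 26%), higher than my figure, on the ground that “the substrate is already dissolved and there is no start-up lag”.

Ash gives 14.8% at 4.0 h, with coupling partner at 0%, and 14.8% after north. South-west gives 23.0%, a gain of 8.1 points, the largest, while north-east gains 0 points.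

    solid substrate ⇌ dissolved substrate, rate k1*(cs1 - [dissolved substrate]) while solid is left; crystals form when [dissolved substrate] > cs1 (solubility = 0.260 M, k = 1.20 min⁻¹)
    dissolved substrate + coupling partner → target (k = 0.0640 M⁻¹ min⁻¹, Ea = 77.0 kJ mol⁻¹)
    coupling partner → side product (k = 0.0480 min⁻¹, Ea = 115 kJ mol⁻¹)
    solid product ⇌ target, rate k4*(cs4 - [target]) while solid is left; crystals form when [target] > cs4 (solubility = 0.270 M, k = 0.510 min⁻¹)
    coupling partner → decomposed reagent (k = 0.0570 min⁻¹, Ea = 108 kJ mol⁻¹)
    (constants at 80 °C)

In ash the added portion returned 13.5%, against the 12.2% I carried. The neighbouring flask is charged with 3.00 equiv of coupling partner, all else as in ash. The return times that charge gives 36.6% target. That neighbour holds 36.2% target at 240 min, with coupling partner at 0% and solid product, counted in the target, at 0.646%.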